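The route rests on cutting both bonds that join the cyclopentane to the cycloheptane at the ring fusion, C5–C4 and C1–C2 (daucane numbering, see remark). They lie trans on adjacent ring carbons, C5 being the β-carbon and C1 the α-carbon of a C10 carbonyl. One three-component operation on cycloheptadienone 10 therefore forms both: an isopropyl-substituted alkenylcopper reagent adds to C5 anti to the C6 silyloxy group, and the enolate is trapped at C1 by acrolein, which also creates the quaternary centre. The precursor is a monocyclic 4-silyloxy-2,6-dimethylcyclohepta-2,6-dienone; metathesis of the two new alkenyl arms then closes the five-membered ring.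

Key step: step 6

Remark: daucane numbering is used: C1 quaternary ring-fusion carbon (methyl), C2 acetoxy carbon, C3 CH2, C4 isopropyl carbinol, C5 ring-fusion CH, C6 anisoyloxy carbon, C7 CH2, C8/C9 epoxide carbons (C8 methyl), C10 free carbinol. The face carrying the C1 methyl is called β. Stannane 2 and bromide 11 are assumed to be commercially available.

Step 1
Reactants: 1 acrolein; 2 tributyl(2-methylprop-2-en-1-yl)stannane
Product: 3 (S)-5-methylhexa-1,5-dien-3-ol
Conditions: Ti(OiPr)4 (10 mol%), (S)-BINOL (20 mol%), 4 Å MS, CH2Cl2, −20 °C; aq. NaHCO3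
Reagents that add atoms: none
Why: Keck asymmetric allylation, in which the BINOL–titanium Lewis acid should direct 1,2-addition of the methallylstannane to one face of the aldehyde; the (S)-ligand is expected by analogy to give the S carbinol, which becomes C6 and controls all later centres.

Step 2
Reactants: 3 (S)-5-methylhexa-1,5-dien-3-ol; 4 methacryloyl chloride
Product: 5 (S)-5-methylhexa-1,5-dien-3-yl 2-methylprop-2-enoate
Conditions: Et3N, DMAP (cat.), CH2Cl2, 0 °C
Reagents that add atoms: none
Why: Standard acylation of a secondary alcohol; it brings in C10 and C1 with its methyl group.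

Step 3
Reactants: 5 (S)-5-methylhexa-1,5-dien-3-yl 2-methylprop-2-enoate
Product: 6 (S)-3-methyl-5-(2-methylprop-2-en-1-yl)furan-2(5H)-one
Conditions: second-generation Grubbs catalyst (5 mol%), toluene, 80 °C, 0.01 M
Reagents that add atoms: none
Why: Ring-closing metathesis of the methacrylate with the vinyl group is the only strain-free closure (the methallyl group could only give a cyclobutene or a tetrasubstituted alkene), and the butenolide ring fixes the cis geometry of C1=C5.

Step 4
Reactants: 6 (S)-3-methyl-5-(2-methylprop-2-en-1-yl)furan-2(5H)-one; 7 vinylmagnesium bromide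
Product: 9 (S,Z)-4,8-dimethyl-6-(triethylsilyloxy)nona-1,4,8-trien-3-one, via bromomagnesium lactolate 8 (not isolated)
Conditions: CH2=CHMgBr (1.05 equiv), CeCl3, THF, −78 °C; then Et3SiCl, imidazole, DMAP, −78 °C → rt
Reagents that add atoms: chlorotriethylsilane, CC[Si](Cl)(CC)CC
Why: Mono-addition of the organometallic to the lactone carbonyl (nucleophilic acyl substitution) should stop at the hemiketal alkoxide, and silylation of its ring-opened form should release the Z-enone with C6 protected.

Step 5
Reactants: 9 (S,Z)-4,8-dimethyl-6-(triethylsilyloxy)nona-1,4,8-trien-3-one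
Product: 10 (S)-2,6-dimethyl-4-(triethylsilyloxy)cyclohepta-2,6-dien-1-one
Conditions: second-generation Hoveyda–Grubbs catalyst (5 mol%), CH2Cl2, 40 °C, 0.005 M
Reagents that add atoms: none
Why: Ring-closing metathesis between the vinyl ketone and the 1,1-disubstituted alkene should close the seven-membered ring and form the trisubstituted C8=C9 bond, the pre-set Z-enone holding the two termini together.

Step 6
Reactants: 10 (S)-2,6-dimethyl-4-(triethylsilyloxy)cyclohepta-2,6-dien-1-one; 11 2-bromo-3-methylbut-1-ene; 1 acrolein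
Product: 13 (5S,6S,7R)-7-[(R)-1-hydroxyprop-2-en-1-yl]-3,7-dimethyl-6-(3-methylbut-1-en-2-yl)-5-(triethylsilyloxy)cyclohept-2-en-1-one, via bromomagnesium dienolate 12 (not isolated)
Conditions: 11, Mg, THF; CuBr·SMe2 (20 mol%), then 10, THF, −78 → −40 °C; then acrolein, −78 °C; aq. NH4Cl at −78 °C
Reagents that add atoms: none
Why: Copper-catalysed conjugate addition of the alkenyl Grignard reagent to C5 of the cross-conjugated dienone gives magnesium enolate 12, whose α-carbon C1 then adds 1,2 to acrolein, so C5–C4 and C1–C2 form in one flask. The closest known reaction type is the three-component conjugate addition/enolate trapping (tandem vicinal difunctionalisation) of cycloalkenones. No ring is closed here; the cyclopentene is closed in step 7 from the two alkenes introduced. C5 is set by approach of the copper reagent anti to the adjacent C6 silyloxy group, and C1 by attack of the enolate on the face opposite the new C5 substituent, which gives the trans relationship that becomes the trans ring fusion and places the methyl on the β face. C2 is set by a closed chair transition state of the cyclic enolate with the vinyl group equatorial, which should place the C2 oxygen syn to the C1 methyl. The step needs site selectivity between the two enone termini, secured by the β-methyl group that makes C8 β,β-disubstituted, and 1,2- over 1,4-addition to acrolein, secured by the hard magnesium enolate at low temperature.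

Step 7
Reactants: 13 (three-component adduct)
Product: 14 2β-hydroxy-6α-(triethylsilyloxy)dauca-3,8-dien-10-one (5α-H, 1β-methyl)
Conditions: second-generation Hoveyda–Grubbs catalyst (10 mol%), 1,4-benzoquinone (20 mol%), toluene, 80 °C
Reagents that add atoms: none
Why: Ring-closing metathesis of the allylic-alcohol vinyl group with the isopropyl-bearing 1,1-disubstituted alkene should form the C3=C4 cyclopentene; the trans arrangement of the two arms gives the trans-fused bicycle and the conjugated C8=C9 alkene is inert.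

Step 8
Reactants: 14 2β-hydroxy-6α-(triethylsilyloxy)dauca-3,8-dien-10-one
Product: 15 3β,4β-epoxy-2β-hydroxy-6α-(triethylsilyloxy)dauc-8-en-10-one
Conditions: VO(acac)2 (5 mol%), t-BuOOH, CH2Cl2, 0 °C → rt
Reagents that add atoms: tert-butyl hydroperoxide, CC(C)(C)OO
Why: Vanadium-catalysed hydroxyl-directed epoxidation should deliver oxygen to C3=C4 syn to the allylic 2β-hydroxyl, which sets the C4 oxygen on the hindered β face; the electron-poor enone alkene does not react.

Step 9
Reactants: 15 3β,4β-epoxy-2β-hydroxy-6α-(triethylsilyloxy)dauc-8-en-10-one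
Product: 16 6α-(triethylsilyloxy)dauc-8-ene-2β,4β,10β-triol
Conditions: NaAlH2(OCH2CH2OMe)2, THF, 0 °C → rt; aq. potassium sodium tartrate
Reagents that add atoms: none
Why: Alkoxide-directed hydride opening of the 2,3-epoxy alcohol at C3, which is also the less substituted carbon, should give the 2β,4β-diol with inversion at C3 only; the enone carbonyl is reduced 1,2 at the same time and is restored in step 10, so its configuration does not matter.

Step 10
Reactants: 16 6α-(triethylsilyloxy)dauc-8-ene-2β,4β,10β-triol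
Product: 17 2β,4β-dihydroxy-6α-(triethylsilyloxy)dauc-8-en-10-one
Conditions: MnO2, CH2Cl2, rt
Reagents that add atoms: none
Why: Manganese dioxide oxidises only the allylic C10 alcohol and leaves the saturated secondary C2 and tertiary C4 alcohols untouched.

Step 11
Reactants: 17 2β,4β-dihydroxy-6α-(triethylsilyloxy)dauc-8-en-10-one
Product: 18 2β-acetoxy-4β-hydroxy-6α-(triethylsilyloxy)dauc-8-en-10-one
Conditions: Ac2O, pyridine, DMAP, CH2Cl2, 0 °C → rt
Reagents that add atoms: acetic anhydride, CC(=O)OC(C)=O
Why: DMAP-catalysed acetylation of the only secondary alcohol; the tertiary C4 alcohol does not react.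

Step 12
Reactants: 18 2β-acetoxy-4β-hydroxy-6α-(triethylsilyloxy)dauc-8-en-10-one
Product: 19 2β-acetoxy-6α-(triethylsilyloxy)dauc-8-ene-4β,10β-diol
Conditions: NaBH4, CeCl3·7H2O, MeOH, −78 → −40 °C
Reagents that add atoms: none
Why: Luche 1,2-reduction of the enone, in which hydride should attack anti to the axial angular methyl on the adjacent C1 (as in 17-keto steroids) and give the 10β-alcohol.

Step 13
Reactants: 19 2β-acetoxy-6α-(triethylsilyloxy)dauc-8-ene-4β,10β-diol
Product: 20 2β-acetoxy-10β-(tert-butyldimethylsilyloxy)-6α-(triethylsilyloxy)dauc-8-en-4β-ol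
Conditions: t-BuMe2SiOTf (1.2 equiv), 2,6-lutidine, CH2Cl2, −78 °C
Reagents that add atoms: tert-butyldimethylsilyl trifluoromethanesulfonate, CC(C)(C)[Si](C)(C)OS(=O)(=O)C(F)(F)F
Why: Silylation of the secondary allylic alcohol, which should outpace the hindered tertiary C4 alcohol at low temperature; the bulky 10β-silyl ether removes the syn-directing allylic hydroxyl before the epoxidation.

Step 14
Reactants: 20 2β-acetoxy-10β-(tert-butyldimethylsilyloxy)-6α-(triethylsilyloxy)dauc-8-en-4β-ol
Product: 21 2β-acetoxy-10β-(tert-butyldimethylsilyloxy)dauc-8-ene-4β,6α-diol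
Conditions: PPTS (cat.), MeOH/CH2Cl2, 0 °C
Reagents that add atoms: none
Why: Acid-catalysed methanolysis cleaves the triethylsilyl ether much faster than the hindered tert-butyldimethylsilyl ether.

Step 15
Reactants: 21 2β-acetoxy-10β-(tert-butyldimethylsilyloxy)dauc-8-ene-4β,6α-diol
Product: 22 2β-acetoxy-10β-(tert-butyldimethylsilyloxy)-8α,9α-epoxydaucane-4β,6α-diol
Conditions: VO(acac)2 (5 mol%), t-BuOOH, CH2Cl2, 0 °C
Reagents that add atoms: tert-butyl hydroperoxide, CC(C)(C)OO
Why: Hydroxyl-directed epoxidation from the homoallylic 6α-hydroxyl should put the oxirane on the α face of C8=C9, reinforced by the 10β-silyloxy group and the axial C1 methyl shielding the β face.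

Step 16
Reactants: 22 2β-acetoxy-10β-(tert-butyldimethylsilyloxy)-8α,9α-epoxydaucane-4β,6α-diol; 23 4-methoxybenzoyl chloride
Product: 24 2β-acetoxy-10β-(tert-butyldimethylsilyloxy)-8α,9α-epoxy-4β-hydroxydaucan-6α-yl 4-methoxybenzoate
Conditions: Et3N, DMAP, CH2Cl2, rt
Reagents that add atoms: none
Why: DMAP-catalysed acylation of the only free secondary alcohol; the tertiary C4 alcohol does not react.

Step 17
Reactants: 24 2β-acetoxy-10β-(tert-butyldimethylsilyloxy)-8α,9α-epoxy-4β-hydroxydaucan-6α-yl 4-methoxybenzoate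
Product: 25 (1S,2R,4R,5S,6S,8R,9S,10R)-2-acetoxy-8,9-epoxy-4,10-dihydroxydaucan-6-yl 4-methoxybenzoate (CNP0371526.1)
Conditions: HF·pyridine, pyridine, THF, 0 °C → rt
Reagents that add atoms: none
Why: Buffered fluoride desilylation should free the C10 alcohol without the basic conditions that would invite acetyl migration or Payne rearrangement of the epoxy alcohol.

Compound list
1 | acrolein | C=CC=O | starting material
2 | tributyl(2-methylprop-2-en-1-yl)stannane | CCCC[Sn](CCCC)(CCCC)CC(C)=C | starting material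
3 | (S)-5-methylhexa-1,5-dien-3-ol | C=C[C@@H](O)CC(C)=C | intermediate
4 | methacryloyl chloride | C=C(C)C(=O)Cl | starting material
5 | (S)-5-methylhexa-1,5-dien-3-yl 2-methylprop-2-enoate | C=C[C@@H](OC(=O)C(C)=C)CC(C)=C | intermediate
6 | (S)-3-methyl-5-(2-methylprop-2-en-1-yl)furan-2(5H)-one | CC1=C[C@H](CC(C)=C)OC1=O | intermediate
7 | vinylmagnesium bromide | C=C[Mg]Br | starting material
8 | bromomagnesium (5S)-3-methyl-5-(2-methylprop-2-en-1-yl)-2-vinyl-2,5-dihydrofuran-2-olate (hemiketal carbon unassigned) | CC1=C[C@H](CC(C)=C)OC1(C=C)O[Mg]Br | intermediate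
9 | (S,Z)-4,8-dimethyl-6-(triethylsilyloxy)nona-1,4,8-trien-3-one | C=CC(=O)/C(C)=C\[C@@H](O[Si](CC)(CC)CC)CC(C)=C | intermediate
10 | (S)-2,6-dimethyl-4-(triethylsilyloxy)cyclohepta-2,6-dien-1-one | CC1=C[C@@H](O[Si](CC)(CC)CC)CC(C)=CC1=O | intermediate
11 | 2-bromo-3-methylbut-1-ene | C=C(Br)C(C)C | starting material
12 | bromomagnesium dienolate of the C5 adduct (C10–OMgBr, C1=C10, C8=C9; 5β-alkenyl, 6α-silyloxy) | CC[Si](CC)(CC)O[C@H]1CC(C)=CC(O[Mg]Br)=C(C)[C@@H]1C(=C)C(C)C | intermediate
13 | (5S,6S,7R)-7-[(R)-1-hydroxyprop-2-en-1-yl]-3,7-dimethyl-6-(3-methylbut-1-en-2-yl)-5-(triethylsilyloxy)cyclohept-2-en-1-one | CC[Si](CC)(CC)O[C@H]1CC(C)=CC(=O)[C@]([C@H](O)C=C)(C)[C@@H]1C(=C)C(C)C | intermediate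
14 | 2β-hydroxy-6α-(triethylsilyloxy)dauca-3,8-dien-10-one | CC[Si](CC)(CC)O[C@H]1CC(C)=CC(=O)[C@]2(C)[C@@H]1C(C(C)C)=C[C@H]2O | intermediate
15 | 3β,4β-epoxy-2β-hydroxy-6α-(triethylsilyloxy)dauc-8-en-10-one | CC[Si](CC)(CC)O[C@H]1CC(C)=CC(=O)[C@]2(C)[C@@H]1[C@@]3(C(C)C)O[C@H]3[C@H]2O | intermediate
16 | 6α-(triethylsilyloxy)dauc-8-ene-2β,4β,10β-triol | CC[Si](CC)(CC)O[C@H]1CC(C)=C[C@H](O)[C@]2(C)[C@@H]1[C@](O)(C(C)C)C[C@H]2O | intermediate
17 | 2β,4β-dihydroxy-6α-(triethylsilyloxy)dauc-8-en-10-one | CC[Si](CC)(CC)O[C@H]1CC(C)=CC(=O)[C@]2(C)[C@@H]1[C@](O)(C(C)C)C[C@H]2O | intermediate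
18 | 2β-acetoxy-4β-hydroxy-6α-(triethylsilyloxy)dauc-8-en-10-one | CC[Si](CC)(CC)O[C@H]1CC(C)=CC(=O)[C@]2(C)[C@@H]1[C@](O)(C(C)C)C[C@H]2OC(C)=O | intermediate
19 | 2β-acetoxy-6α-(triethylsilyloxy)dauc-8-ene-4β,10β-diol | CC[Si](CC)(CC)O[C@H]1CC(C)=C[C@H](O)[C@]2(C)[C@@H]1[C@](O)(C(C)C)C[C@H]2OC(C)=O | intermediate
20 | 2β-acetoxy-10β-(tert-butyldimethylsilyloxy)-6α-(triethylsilyloxy)dauc-8-en-4β-ol | CC[Si](CC)(CC)O[C@H]1CC(C)=C[C@H](O[Si](C)(C)C(C)(C)C)[C@]2(C)[C@@H]1[C@](O)(C(C)C)C[C@H]2OC(C)=O | intermediate
21 | 2β-acetoxy-10β-(tert-butyldimethylsilyloxy)dauc-8-ene-4β,6α-diol | O[C@H]1CC(C)=C[C@H](O[Si](C)(C)C(C)(C)C)[C@]2(C)[C@@H]1[C@](O)(C(C)C)C[C@H]2OC(C)=O | intermediate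
22 | 2β-acetoxy-10β-(tert-butyldimethylsilyloxy)-8α,9α-epoxydaucane-4β,6α-diol | O[C@H]1C[C@@]2(C)O[C@H]2[C@H](O[Si](C)(C)C(C)(C)C)[C@]2(C)[C@@H]1[C@](O)(C(C)C)C[C@H]2OC(C)=O | intermediate
23 | 4-methoxybenzoyl chloride | COc1ccc(C(Cl)=O)cc1 | starting material
24 | 2β-acetoxy-10β-(tert-butyldimethylsilyloxy)-8α,9α-epoxy-4β-hydroxydaucan-6α-yl 4-methoxybenzoate | COc1ccc(C(=O)O[C@H]2C[C@@]3(C)O[C@H]3[C@H](O[Si](C)(C)C(C)(C)C)[C@]3(C)[C@@H]2[C@](O)(C(C)C)C[C@H]3OC(C)=O)cc1 | intermediate
25 | (1S,2R,4R,5S,6S,8R,9S,10R)-2-acetoxy-8,9-epoxy-4,10-dihydroxydaucan-6-yl 4-methoxybenzoate | COc1ccc(C(=O)O[C@H]2C[C@@]3(C)O[C@H]3[C@H](O)[C@]3(C)[C@@H]2[C@](O)(C(C)C)C[C@H]3OC(C)=O)cc1 | target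

Total steps: 17. Longest linear sequence: 17 steps, from acrolein 1 to 25.

Steps most likely to fail

Step 6. Trapping of the hindered, fully substituted enolate may be slow, so that protonation, reversal of the aldol addition on warming, or base-induced loss of the C6 silyloxy group from the dienone competes. The fallback sets out from 10: the same Grignard reagent is added with CuBr·SMe2 in the presence of Me3SiCl, and the conjugate adduct is isolated as the trimethylsilyl enol ether F1. A BF3·OEt2-promoted Mukaiyama aldol addition to acrolein at −78 °C then makes the C1–C2 bond in a separate operation and returns to the route at 13.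

Step 4. The vinyl nucleophile may add in a conjugate or double fashion, the cyclic hemiketal may be silylated instead of the open chain, or the cis-γ-hydroxy enone may cyclodehydrate to a furan. The fallback sets out from 6: the lactone is opened with the aluminium amide from MeNHOMe·HCl and AlMe3 to the Z-hydroxy Weinreb amide F2, which is silylated with Et3SiCl/imidazole to the triethylsilyl ether F3. Addition of CH2=CHMgBr stops at the ketone stage and returns at 9.

Step 9. Conjugate reduction of the enone, or retro-aldol opening of the β-hydroxy ketone before its carbonyl is reduced, may erode the triol. The fallback sets out from 15: the epoxide is opened at C3 with PhSeNa (from PhSeSePh and NaBH4 in EtOH) to the 3α-phenylselanyl diol F4, which keeps the enone, and the selenium is removed with Bu3SnH/AIBN in benzene at 80 °C. This returns at 17 and makes the re-oxidation of step 10 unnecessary.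

Further compounds
F1 | step 6 | trimethylsilyl enol ether of the C5 conjugate adduct (C10–OSiMe3, C1=C10; 5β-alkenyl, 6α-triethylsilyloxy) | CC[Si](CC)(CC)O[C@H]1CC(C)=CC(O[Si](C)(C)C)=C(C)[C@@H]1C(=C)C(C)C
F2 | step 4 | (S,Z)-4-hydroxy-N-methoxy-N,2,6-trimethylhepta-2,6-dienamide | CON(C)C(=O)/C(C)=C\[C@@H](O)CC(C)=C
F3 | step 4 | (S,Z)-N-methoxy-N,2,6-trimethyl-4-(triethylsilyloxy)hepta-2,6-dienamide | CON(C)C(=O)/C(C)=C\[C@@H](O[Si](CC)(CC)CC)CC(C)=C
F4 | step 9 | 2β,4β-dihydroxy-3α-(phenylselanyl)-6α-(triethylsilyloxy)dauc-8-en-10-one | CC[Si](CC)(CC)O[C@H]1CC(C)=CC(=O)[C@]2(C)[C@@H]1[C@](O)(C(C)C)[C@H]([Se]c3ccccc3)[C@H]2O
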